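**The alder bend.** The alder run climbs almost straight but not quite: [target], as a fraction of the charge, rises at 0.00988 min⁻¹ between 15.0 min and 40.0 min, then at a slower 0.00935 min⁻¹ up to 60.0 min. If the feed is steady and target is lost in proportion to what stands, then the drop in slope divided by the rise in mean target gives the bend constant 0.00244 min⁻¹, an apparent first-order rate constant. It is a difference of two slopes under a scatter of 0.3 percentage points, so you should hold it as a reading of its size, not of its second digit.

- alder (time / min: target / %): 8.00: 4.6; 15.0: 11.3; 25.0: 20.9; 30.0: 26.2; 40.0: 36.0; 50.0: 45.8; 60.0: 54.7

(scatter of a reading: 0.3 percentage points)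

| setting | alder | beta | zeta | gamma | theta |
|---|---|---|---|---|---|
| solid substrate | 70 mM | 35 mM | 35 mM | 35 mM | 35 mM |
| free catalyst | 0.5 mol% | 0.5 mol% | 0.5 mol% | 0.5 mol% | 0.5 mol% |
| temperature | 50 °C | 50 °C | 75 °C |  | 25 °C |
| remark | run made earlier |  |  | at 25 °C until 1.0 h, from then on at 75 °C |  |
| time |  | 5.0 h | 5.0 h | 5.0 h | 5.0 h |

- as a solid, counted per litre of solution: solid substrate
- the analysis behind the earlier runs scatters by 0.3 percentage points, standard deviation
- at the start none of the solid substrate is in solution
- what has only dissolved of solid substrate counts as not reacted
- the earlier runs do not show what temperature does; that part of a forecast is a guess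
- no earlier run changes the charge of free catalyst; that part of a forecast is a guess

- the best flask by amount of target, in percent of the solid substrate charged; "all alike" if 1.5 percentage points covers them all (beta / zeta / gamma / theta / all alike)
- amount of target at the end, in percent of the solid substrate charged, beta
- amount of target at the end, in percent of the solid substrate charged, zeta
- amount of target at the end, in percent of the solid substrate charged, gamma
- amount of target at the end, in percent of the solid substrate charged, theta

**Standing time.** Flask beta halves the charge at the same loading, so if the rate follows the catalyst the percent slope carries over, and by my reckoning beta needs about 101 min to form its target. An average target in beta therefore stands 249 min, and my own reckoning keeps 54.4% of the charge as target. Temperature is a guess: if the loss ran 4 times faster at 75 °C, zeta, reckoned with beta's standing time, would keep roughly 8.80%, so I take beta as the best flask, and what theta makes at 25 °C stays a guess too.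

**The forecast.** The forecast names beta, giving beta 97% (range 88% to 100%), zeta 94%, gamma 94% and theta 50%, and it says “No side loss shows in the data”. Turn that round: for beta to end at 97% over the same standing time, the loss constant would have to be 1.22 × 10⁻⁴ min⁻¹, which is 20.0 times below the bend constant, and there my reckoning parts from the forecast.

**The flasks.** Flask beta ends at 63.3%, zeta at 0%, gamma at 0.0162% and theta at 31.1%, so the best flask is beta. At 5.00 h beta holds 36.7% over-reaction product beside its target.

    target → over-reaction product (k = 0.00180 min⁻¹, Ea = 114 kJ mol⁻¹)
    catalyst intermediate → free catalyst + target (k = 4.50 min⁻¹, Ea = 95.0 kJ mol⁻¹)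
    starting material + free catalyst → catalyst intermediate (k = 610 L mol⁻¹ min⁻¹, Ea = 45.0 kJ mol⁻¹)
    solid substrate ⇌ starting material, rate k4*(cs4 - [starting material]) while solid is left; crystals form when [starting material] > cs4 (solubility = 17.0 mM, k = 0.0700 min⁻¹)
    (constants at 50 °C)

The 54.4% reckoned with the bend constant for beta stands below the 63.3% that flask beta ends at. Carried on from beta's end to 12 h, the bend constant leaves 22.7%, and the neighbour flask, beta left that long, holds 29.7% target.

The readings were computed with constants of no real substance, and the scatter is random.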